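The route cuts ring C at C2–C3 and C2–O1. The lactone carbonyl then comes from carbon monoxide, and the rest is an acyclic (Z)-β-iodoenone. The key step uses the fact that O1 of ring C is the enol oxygen of a C5 ketone whose only enolisable neighbour is c1, which is activated by both C5=O and the c2=c3 alkene. One palladium-catalysed carbonylation converts C3–I into the acyl group, closes ring C and sets the Z C5=c1 alkene. The precursor already holds finished ring B (3-OTBS, free 5,6-trans-diol), the E C7=C8 alkene, iodine cis to the acyl group and a TBS-protected c4 alcohol. Ring A is added last by an E-selective Wittig reaction.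

Key step: step 15

Locants: ring B runs from C1 (CMe2) to C6 (side-chain carbinol). C7=C8 is the vinylene. Ring C is O1, C2–C5. The chain carbons c1–c4 are counted from C5.

Remark on the chemistry: read from the SMILES, ring B is (3R,5S,6S), with 5-OH trans to 6-OH and 3-OH cis to 6-OH, and ring A is R at its carbinol carbon. The two secondary carbinol centres have opposite spatial sense, so actinol serves both rings, with inversion for ring B and retention for ring A.

Assumption: the carbinol carbon (future C5) of 16 and 17 is left unassigned, because step 13 turns it into the ketone.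

**Ring B alkenyl iodide (steps 1–8)**

Step 1
Reactants: 1 (4R,6R)-4-hydroxy-2,2,6-trimethylcyclohexanone (actinol)
Product: 2 (4S,6R)-4-benzoyloxy-2,2,6-trimethylcyclohexanone
Conditions: PhCO2H, PPh3, DIAD, THF, 0 °C to rt
Reagents that add atoms: benzoic acid, O=C(O)c1ccccc1
Why: In this Mitsunobu reaction benzoate displaces the activated carbinol oxygen by SN2, which inverts the future C3 of ring B to the required sense and protects it at the same time.

Step 2
Reactants: 2 (4S,6R)-4-benzoyloxy-2,2,6-trimethylcyclohexanone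
Product: 4 (4S)-4-benzoyloxy-2,6,6-trimethylcyclohex-1-en-1-yl trifluoromethanesulfonate, via potassium enolate 3 (not isolated)
Conditions: KN(SiMe3)2, THF, −78 to −20 °C; PhNTf2, −78 °C to rt
Reagents that add atoms: N-phenylbis(trifluoromethanesulfonimide), O=S(=O)(N(c1ccccc1)S(=O)(=O)C(F)(F)F)C(F)(F)F; potassium hexamethyldisilazide, C[Si](C)(C)[N-][Si](C)(C)C.[K+] (potassium only in 3)
Why: This is enolate O-sulfonylation; the ketone has one α-hydrogen, so only the tetrasubstituted enolate can form, the benzoate has no acidic hydrogen, and the methyl-bearing centre becomes planar.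

Step 3
Reactants: 4 (4S)-4-benzoyloxy-2,6,6-trimethylcyclohex-1-en-1-yl trifluoromethanesulfonate
Product: 5 (1S)-3,5,5-trimethyl-4-[(trimethylsilyl)ethynyl]cyclohex-3-en-1-yl benzoate
Conditions: HC≡CSiMe3, PdCl2(PPh3)2 (5 mol %), CuI (10 mol %), Et3N, DMF, 50 °C
Reagents that add atoms: ethynyltrimethylsilane, C#C[Si](C)(C)C
Why: Sonogashira coupling of an enol triflate with a terminal alkyne installs C7 and C8 and touches neither the ester nor C3.

Step 4
Reactants: 5 (1S)-3,5,5-trimethyl-4-[(trimethylsilyl)ethynyl]cyclohex-3-en-1-yl benzoate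
Product: 6 (1S)-4-ethynyl-3,5,5-trimethylcyclohex-3-en-1-ol
Conditions: K2CO3, MeOH, rt
Reagents that add atoms: none
Why: Base-catalysed methanolysis removes the benzoate by transesterification and the C-silyl group by protodesilylation in one operation, which frees the hydroxy group needed to direct step 5.

Step 5
Reactants: 6 (1S)-4-ethynyl-3,5,5-trimethylcyclohex-3-en-1-ol
Product: 7 (1R,3R,6R)-6-ethynyl-1,5,5-trimethyl-7-oxabicyclo[4.1.0]heptan-3-ol (oxirane cis to 3-OH)
Conditions: VO(acac)2 (3 mol %), t-BuOOH (decane), toluene, 0 °C to rt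
Reagents that add atoms: tert-butyl hydroperoxide, CC(C)(C)OO
Why: In this hydroxy-directed vanadium-catalysed epoxidation the homoallylic C3 alkoxide binds the metal peroxide and should deliver oxygen to its own face of the electron-rich tetrasubstituted C5=C6 alkene, which sets C5 and C6 relative to C3.

Step 6
Reactants: 7 (1R,3R,6R)-6-ethynyl-1,5,5-trimethyl-7-oxabicyclo[4.1.0]heptan-3-ol
Product: 8 (1R,2S,4R)-1-ethynyl-2,6,6-trimethylcyclohexane-1,2,4-triol
Conditions: HClO4 (cat.), THF–H2O, 0 °C to rt
Reagents that add atoms: water, O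
Why: This is acid-catalysed trans-diaxial epoxide opening (Fürst–Plattner rule); with 3-OH equatorial, water should attack C5 opposite the oxirane, because C6 is neopentylic and carries the electron-withdrawing ethynyl group, so C5 is inverted, the C6–O bond is kept and the 5,6-trans-diol results.

Step 7
Reactants: 8 (1R,2S,4R)-1-ethynyl-2,6,6-trimethylcyclohexane-1,2,4-triol
Product: 9 (1R,2S,4R)-4-(tert-butyldimethylsilyloxy)-1-ethynyl-2,6,6-trimethylcyclohexane-1,2-diol
Conditions: TBSCl, imidazole, DMF, rt
Reagents that add atoms: tert-butyldimethylsilyl chloride, CC(C)(C)[Si](C)(C)Cl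
Why: Silyl ether formation is selective for the only secondary alcohol, because both tertiary hydroxy groups are too hindered to react.

Step 8
Reactants: 9 (1R,2S,4R)-4-(tert-butyldimethylsilyloxy)-1-ethynyl-2,6,6-trimethylcyclohexane-1,2-diol
Product: 11 (1S,2S,4R)-4-(tert-butyldimethylsilyloxy)-1-[(E)-2-iodoethenyl]-2,6,6-trimethylcyclohexane-1,2-diol, via E-alkenylstannane 10 (not isolated)
Conditions: Bu3SnH, PdCl2(PPh3)2 (2 mol %), THF, 0 °C; then I2, 0 °C
Reagents that add atoms: iodine, II; tributyltin hydride, CCCC[SnH](CCCC)CCCC (tin only in 10)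
Why: Palladium-catalysed syn-hydrostannation places tin on the terminal carbon, away from the very bulky carbinol, and iododestannylation proceeds with retention, which fixes the E C7=C8 alkene.

**Alkynol fragment c1–c4/C5 (steps 9–11)**

Step 9
Reactants: 12 (E)-3-methylpent-2-en-4-yn-1-ol
Product: 13 tert-butyldimethyl{[(E)-3-methylpent-2-en-4-yn-1-yl]oxy}silane
Conditions: TBSCl, imidazole, CH2Cl2, rt
Reagents that add atoms: tert-butyldimethylsilyl chloride, CC(C)(C)[Si](C)(C)Cl
Why: This is silyl ether formation; TBS is chosen over a more labile trialkylsilyl group because it must survive AcOH in step 14 and warm Et3N in step 15 and never has to be removed selectively.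

Step 10
Reactants: 13 tert-butyldimethyl{[(E)-3-methylpent-2-en-4-yn-1-yl]oxy}silane
Product: 15 (E)-5-(tert-butyldimethylsilyloxy)-3-methylpent-3-enal, via dienylborane 14 (not isolated)
Conditions: Cy2BH (from BH3·SMe2 and cyclohexene), THF, 0 °C; then H2O2, pH 7 phosphate buffer, 0 °C
Reagents that add atoms: hydrogen peroxide, OO; dicyclohexylborane, C1CCC(CC1)BC1CCCCC1 (boron only in 14)
Why: In this hydroboration–oxidation the bulky dialkylborane adds once, anti-Markovnikov, to the terminal alkyne far faster than to the trisubstituted alkene, and buffered oxidation should give the β,γ-unsaturated aldehyde without base-induced alkene migration.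

Step 11
Reactants: 15 (E)-5-(tert-butyldimethylsilyloxy)-3-methylpent-3-enal
Product: 16 (5E)-7-(tert-butyldimethylsilyloxy)-5-methylhept-5-en-1-yn-3-ol (racemic)
Conditions: HC≡CMgBr, THF, −78 °C; aq NH4Cl
Reagents that add atoms: ethynylmagnesium bromide, C#C[Mg]Br
Why: Grignard 1,2-addition at low temperature outruns enolisation, and the new carbinol centre is made racemic on purpose because step 13 erases it.

**Fragment union, key step and dienal (steps 12–17)**

Step 12
Reactants: 11 ring B (E)-alkenyl iodide and 16 (5E)-7-(tert-butyldimethylsilyloxy)-5-methylhept-5-en-1-yn-3-ol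
Product: 17 ring B dienynol (E C7=C8, C3≡C4 alkyne, C5 carbinol, E c2=c3, both silyl ethers TBS)
Conditions: Pd(PPh3)4 (5 mol %), CuI (10 mol %), i-Pr2NH, THF, rt, degassed
Reagents that add atoms: none
Why: Sonogashira coupling of an alkenyl iodide keeps the E geometry and tolerates every free hydroxy group, so ring B never meets a strong base or the enolisable aldehyde.

Step 13
Reactants: 17 ring B dienynol
Product: 18 ring B enynone (C5 ketone conjugated to the C3≡C4 alkyne)
Conditions: Dess–Martin periodinane, CH2Cl2, 0 °C to rt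
Reagents that add atoms: none
Why: Dess–Martin oxidation acts on the only oxidisable alcohol (C3 is silylated, C5-OH and C6-OH of ring B are tertiary), and its base-free medium should leave the c2=c3 alkene in place.

Step 14
Reactants: 18 ring B enynone
Product: 19 (Z)-β-iodoenone carrying ring B (iodine on C3 cis to the C5 acyl group)
Conditions: NaI, AcOH, MeCN, rt, dark
Reagents that add atoms: sodium iodide, [Na+].[I-]
Why: This is conjugate hydroiodination of an ynone; iodide adds to C3 and the allenol is protonated on the opposite side, so the kinetic product has iodine cis to the acyl group, and stoichiometric AcOH in MeCN spares both TBS ethers and the tertiary allylic alcohol.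

Step 15
Reactants: 19 (Z)-β-iodoenone carrying ring B and 20 carbon monoxide
Product: 21 ring B (Z)-ylidenebutenolide dienyl bis-TBS ether
Conditions: CO (1 atm), PdCl2(PPh3)2 (5 mol %), Et3N (2 equiv), THF, 45 °C
Reagents that add atoms: carbon monoxide (compound 20), [C-]#[O+]
Why: Zerovalent palladium formed from PdCl2(PPh3)2 inserts into the C3–I bond with retention, CO inserts to give an acylpalladium held cis to the C5 ketone, and Et3N enolises that ketone toward c1, whose enol oxygen attacks the acyl carbon and releases the catalyst. The closest known reaction type is the palladium-catalysed carbonylative lactonisation of (Z)-β-iodoenones to (Z)-γ-alkylidenebutenolides by O-enolate trapping of an acylpalladium. Ring C closes by 5-exo-trig attack of O1 on C2, so C2–C3 and C2–O1 are made in the same operation. No stereocentre is created and the three centres of ring B are remote from all bond changes, so the only new stereo element is the C5=c1 alkene. O-acylation is secured over C-acylation because only oxygen reaches C2 through a five-membered transition state, enolisation is possible only at c1 because C4 is vinylic, and the Z isomer avoids the clash between c2 and H–C4, so it is the more stable product. The tertiary hydroxy groups cannot reach C2 across the E C7=C8 alkene, and a shift of c2=c3 into conjugation would still feed the same dienolate.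

Step 16
Reactants: 21 ring B (Z)-ylidenebutenolide dienyl bis-TBS ether
Product: 22 ring B ylidenebutenolide tetraol (free c4-OH, 3-OH, 5-OH, 6-OH)
Conditions: HF·pyridine, pyridine, THF, 0 °C to rt
Reagents that add atoms: none
Why: Fluoride-driven desilylation removes both TBS groups at once because the end game runs on free hydroxy groups, and the buffered reagent should spare the base-sensitive enol lactone and the tertiary allylic alcohol.

Step 17
Reactants: 22 ring B ylidenebutenolide tetraol
Product: 23 ring B ylidenebutenolide dienal (c4 aldehyde, triol)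
Conditions: MnO2 (activated), CH2Cl2, rt, dark
Reagents that add atoms: none
Why: Allylic oxidation with MnO2 acts only on the primary dienylic alcohol, because 3-OH is not allylic and the other two hydroxy groups are tertiary.

**Ring A phosphonium salt (steps 18–24)**

Step 18
Reactants: 12 (E)-3-methylpent-2-en-4-yn-1-ol
Product: 24 (E)-3-methylpent-2-en-4-ynal
Conditions: MnO2 (activated), CH2Cl2, rt
Reagents that add atoms: none
Why: Allylic oxidation with MnO2 gives the enynal without touching the alkyne or the E alkene.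

Step 19
Reactants: 24 (E)-3-methylpent-2-en-4-ynal
Product: 25 ethyl (2E,4E)-5-methylhepta-2,4-dien-6-ynoate
Conditions: (EtO)2P(O)CH2CO2Et, NaH, THF, 0 °C
Reagents that add atoms: triethyl phosphonoacetate, CCOC(=O)CP(=O)(OCC)OCC
Why: Horner–Wadsworth–Emmons olefination with a stabilised phosphonate gives the E enoate, and the phosphonate anion is too weak a base to disturb the terminal alkyne.

Step 20
Reactants: 1 (4R,6R)-4-hydroxy-2,2,6-trimethylcyclohexanone (actinol)
Product: 26 (4R,6R)-4-benzoyloxy-2,2,6-trimethylcyclohexanone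
Conditions: BzCl, pyridine, DMAP (cat.), CH2Cl2, 0 °C to rt
Reagents that add atoms: benzoyl chloride, O=C(Cl)c1ccccc1
Why: O-acylation leaves the C–O bond intact, so the carbinol configuration needed for ring A is retained.

Step 21
Reactants: 26 (4R,6R)-4-benzoyloxy-2,2,6-trimethylcyclohexanone
Product: 28 (4R)-4-benzoyloxy-2,6,6-trimethylcyclohex-1-en-1-yl trifluoromethanesulfonate, via potassium enolate 27 (not isolated)
Conditions: KN(SiMe3)2, THF, −78 to −20 °C; PhNTf2, −78 °C to rt
Reagents that add atoms: N-phenylbis(trifluoromethanesulfonimide), O=S(=O)(N(c1ccccc1)S(=O)(=O)C(F)(F)F)C(F)(F)F; potassium hexamethyldisilazide, C[Si](C)(C)[N-][Si](C)(C)C.[K+] (potassium only in 27)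
Why: This is enolate O-sulfonylation as in step 2, and the product is the enantiomer of 4 because the methyl-bearing centre has become planar.

Step 22
Reactants: 28 (4R)-4-benzoyloxy-2,6,6-trimethylcyclohex-1-en-1-yl trifluoromethanesulfonate and 25 ethyl (2E,4E)-5-methylhepta-2,4-dien-6-ynoate
Product: 29 ethyl (2E,4E)-7-[(4R)-4-benzoyloxy-2,6,6-trimethylcyclohex-1-en-1-yl]-5-methylhepta-2,4-dien-6-ynoate
Conditions: PdCl2(PPh3)2 (5 mol %), CuI (10 mol %), Et3N, DMF, 50 °C
Reagents that add atoms: none
Why: Sonogashira coupling joins ring A to the complete dienyne chain without touching either preformed E alkene.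

Step 23
Reactants: 29 ethyl (2E,4E)-7-[(4R)-4-benzoyloxy-2,6,6-trimethylcyclohex-1-en-1-yl]-5-methylhepta-2,4-dien-6-ynoate
Product: 30 (2E,4E)-7-[(4R)-4-hydroxy-2,6,6-trimethylcyclohex-1-en-1-yl]-5-methylhepta-2,4-dien-6-yn-1-ol
Conditions: i-Bu2AlH (excess), CH2Cl2, −78 °C; aq potassium sodium tartrate
Reagents that add atoms: none
Why: 1,2-Reduction by the aluminium hydride converts the dienoate into the dienol and cleaves the benzoate in the same operation, so no separate deprotection is needed.

Step 24
Reactants: 30 (2E,4E)-7-[(4R)-4-hydroxy-2,6,6-trimethylcyclohex-1-en-1-yl]-5-methylhepta-2,4-dien-6-yn-1-ol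
Product: 32 tributyl{(2E,4E)-7-[(4R)-4-hydroxy-2,6,6-trimethylcyclohex-1-en-1-yl]-5-methylhepta-2,4-dien-6-yn-1-yl}phosphonium bromide, via dienylic bromide 31 (not isolated)
Conditions: NBS, Me2S, CH2Cl2, −20 to 0 °C; then PBu3, 0 °C to rt
Reagents that add atoms: N-bromosuccinimide, O=C1CCC(=O)N1Br; tributylphosphine, CCCCP(CCCC)CCCC
Why: Corey–Kim bromination converts allylic alcohols into bromides and leaves the saturated secondary alcohol alone, and the phosphine then quaternises by SN2 at the unhindered primary terminus.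

**Final coupling (step 25)**

Step 25
Reactants: 32 ring A tributylphosphonium bromide and 23 ring B ylidenebutenolide dienal
Product: 34 target CNP0163979.2, via dienynyl ylide 33 (not isolated)
Conditions: NaN(SiMe3)2 (1 equiv to 32), THF, −78 °C; then 23, −78 to 0 °C, dark
Reagents that add atoms: none
Why: The Wittig reaction of an allylic trialkylphosphonium ylide should form the new disubstituted alkene E-selectively and tolerates the free hydroxy groups, so no thermodynamic E/Z equilibration is needed that could isomerise the methyl-bearing alkene next to the alkyne.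

**Compound list**

1 | (4R,6R)-4-hydroxy-2,2,6-trimethylcyclohexanone (actinol) | C[C@@H]1C[C@@H](O)CC(C)(C)C1=O | starting material
2 | (4S,6R)-4-benzoyloxy-2,2,6-trimethylcyclohexanone | C[C@@H]1C[C@H](OC(=O)c2ccccc2)CC(C)(C)C1=O | intermediate
3 | potassium enolate of 2 | CC1=C([O-])C(C)(C)C[C@@H](OC(=O)c2ccccc2)C1.[K+] | intermediate (not isolated)
4 | (4S)-4-benzoyloxy-2,6,6-trimethylcyclohex-1-en-1-yl trifluoromethanesulfonate | CC1=C(OS(=O)(=O)C(F)(F)F)C(C)(C)C[C@@H](OC(=O)c2ccccc2)C1 | intermediate
5 | (1S)-3,5,5-trimethyl-4-[(trimethylsilyl)ethynyl]cyclohex-3-en-1-yl benzoate | CC1=C(C#C[Si](C)(C)C)C(C)(C)C[C@@H](OC(=O)c2ccccc2)C1 | intermediate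
6 | (1S)-4-ethynyl-3,5,5-trimethylcyclohex-3-en-1-ol | CC1=C(C#C)C(C)(C)C[C@@H](O)C1 | intermediate
7 | (1R,3R,6R)-6-ethynyl-1,5,5-trimethyl-7-oxabicyclo[4.1.0]heptan-3-ol | C#C[C@]12C(C)(C)C[C@@H](O)C[C@@]1(C)O2 | intermediate
8 | (1R,2S,4R)-1-ethynyl-2,6,6-trimethylcyclohexane-1,2,4-triol | C#C[C@]1(O)C(C)(C)C[C@@H](O)C[C@]1(C)O | intermediate
9 | (1R,2S,4R)-4-(tert-butyldimethylsilyloxy)-1-ethynyl-2,6,6-trimethylcyclohexane-1,2-diol | C#C[C@]1(O)C(C)(C)C[C@@H](O[Si](C)(C)C(C)(C)C)C[C@]1(C)O | intermediate
10 | ring B (E)-2-(tributylstannyl)ethenyl diol | CCCC[Sn](CCCC)(CCCC)/C=C/[C@]1(O)C(C)(C)C[C@@H](O[Si](C)(C)C(C)(C)C)C[C@]1(C)O | intermediate (not isolated)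
11 | (1S,2S,4R)-4-(tert-butyldimethylsilyloxy)-1-[(E)-2-iodoethenyl]-2,6,6-trimethylcyclohexane-1,2-diol | I/C=C/[C@]1(O)C(C)(C)C[C@@H](O[Si](C)(C)C(C)(C)C)C[C@]1(C)O | intermediate
12 | (E)-3-methylpent-2-en-4-yn-1-ol | C#C/C(C)=C/CO | starting material
13 | tert-butyldimethyl{[(E)-3-methylpent-2-en-4-yn-1-yl]oxy}silane | C#C/C(C)=C/CO[Si](C)(C)C(C)(C)C | intermediate
14 | (1E,3E)-dienyl(dicyclohexyl)borane from 13 | C1CCC(CC1)B(C1CCCCC1)/C=C/C(C)=C/CO[Si](C)(C)C(C)(C)C | intermediate (not isolated)
15 | (E)-5-(tert-butyldimethylsilyloxy)-3-methylpent-3-enal | O=CC/C(C)=C/CO[Si](C)(C)C(C)(C)C | intermediate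
16 | (5E)-7-(tert-butyldimethylsilyloxy)-5-methylhept-5-en-1-yn-3-ol (racemic) | C#CC(O)C/C(C)=C/CO[Si](C)(C)C(C)(C)C | intermediate
17 | ring B dienynol (carbinol C5 unassigned) | CC(C)(C)[Si](C)(C)OC/C=C(C)/CC(O)C#C/C=C/[C@]1(O)C(C)(C)C[C@@H](O[Si](C)(C)C(C)(C)C)C[C@]1(C)O | intermediate
18 | ring B enynone | CC(C)(C)[Si](C)(C)OC/C=C(C)/CC(=O)C#C/C=C/[C@]1(O)C(C)(C)C[C@@H](O[Si](C)(C)C(C)(C)C)C[C@]1(C)O | intermediate
19 | (Z)-β-iodoenone carrying ring B | I/C(/C=C/[C@]1(O)C(C)(C)C[C@@H](O[Si](C)(C)C(C)(C)C)C[C@]1(C)O)=C\C(=O)C/C(C)=C/CO[Si](C)(C)C(C)(C)C | intermediate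
20 | carbon monoxide | [C-]#[O+] | starting material
21 | ring B (Z)-ylidenebutenolide dienyl bis-TBS ether | CC(C)(C)[Si](C)(C)OC/C=C(C)/C=C1C=C(/C=C/[C@]2(O)C(C)(C)C[C@@H](O[Si](C)(C)C(C)(C)C)C[C@]2(C)O)C(=O)O/1 | intermediate
22 | ring B ylidenebutenolide tetraol | OC/C=C(C)/C=C1C=C(/C=C/[C@]2(O)C(C)(C)C[C@@H](O)C[C@]2(C)O)C(=O)O/1 | intermediate
23 | ring B ylidenebutenolide dienal | O=C/C=C(C)/C=C1C=C(/C=C/[C@]2(O)C(C)(C)C[C@@H](O)C[C@]2(C)O)C(=O)O/1 | intermediate
24 | (E)-3-methylpent-2-en-4-ynal | C#C/C(C)=C/C=O | intermediate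
25 | ethyl (2E,4E)-5-methylhepta-2,4-dien-6-ynoate | C#C/C(C)=C/C=C/C(=O)OCC | intermediate
26 | (4R,6R)-4-benzoyloxy-2,2,6-trimethylcyclohexanone | C[C@@H]1C[C@@H](OC(=O)c2ccccc2)CC(C)(C)C1=O | intermediate
27 | potassium enolate of 26 | CC1=C([O-])C(C)(C)C[C@H](OC(=O)c2ccccc2)C1.[K+] | intermediate (not isolated)
28 | (4R)-4-benzoyloxy-2,6,6-trimethylcyclohex-1-en-1-yl trifluoromethanesulfonate | CC1=C(OS(=O)(=O)C(F)(F)F)C(C)(C)C[C@H](OC(=O)c2ccccc2)C1 | intermediate
29 | ethyl (2E,4E)-7-[(4R)-4-benzoyloxy-2,6,6-trimethylcyclohex-1-en-1-yl]-5-methylhepta-2,4-dien-6-ynoate | CC1=C(C#C/C(C)=C/C=C/C(=O)OCC)C(C)(C)C[C@H](OC(=O)c2ccccc2)C1 | intermediate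
30 | (2E,4E)-7-[(4R)-4-hydroxy-2,6,6-trimethylcyclohex-1-en-1-yl]-5-methylhepta-2,4-dien-6-yn-1-ol | CC1=C(C#C/C(C)=C/C=C/CO)C(C)(C)C[C@H](O)C1 | intermediate
31 | ring A dienylic bromide | CC1=C(C#C/C(C)=C/C=C/CBr)C(C)(C)C[C@H](O)C1 | intermediate (not isolated)
32 | ring A tributylphosphonium bromide | CC1=C(C#C/C(C)=C/C=C/C[P+](CCCC)(CCCC)CCCC)C(C)(C)C[C@H](O)C1.[Br-] | intermediate
33 | ring A dienynyl tributylphosphonium ylide | CC1=C(C#C/C(C)=C/C=C/C=P(CCCC)(CCCC)CCCC)C(C)(C)C[C@H](O)C1 | intermediate (not isolated)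
34 | CNP0163979.2 | CC1=C(C#C/C(C)=C/C=C/C=C/C=C(C)/C=C2C=C(/C=C/[C@]3(O)C(C)(C)C[C@@H](O)C[C@]3(C)O)C(=O)O/2)C(C)(C)C[C@H](O)C1 | target

**Step count**

Total step count: 25. Longest linear sequence: 15 steps (steps 1–8, 12–17 and 25, from actinol).

**Steps most likely to fail**

Step 15. Three processes could compete. Base could shift the c2=c3 alkene into conjugation, with loss of its geometry, before the ring closes. The C3–I bond could be hydrodehalogenated. CO insertion at the crowded dienylpalladium centre could be slow. The fallback builds ring C without CO and sets out from 13 and from stannane 10, which is isolated instead of being iodinated. Addition of bromine to propiolic acid gives (E)-2,3-dibromoacrylic acid F1. Its β-bromide lies cis to the carboxyl group and undergoes Sonogashira coupling with 13 (Pd(PPh3)4, CuI, Et3N, MeCN). This is followed in the same flask by 5-exo-dig lactonisation to the (Z)-3-bromo-5-ylidenebutenolide F2. Stille coupling of F2 with 10 (Pd2(dba)3, AsPh3, NMP) attaches the ring B vinyl group at C3 and returns to the route at 21.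

Step 6. The developing C5 cation could lose a proton or suffer a 1,2-shift instead of being captured by water, which would lead to allylic alcohol formation or ring contraction. The fallback introduces the C5 oxygen by conjugate addition and sets out from 7. Dess–Martin oxidation of 3-OH followed by Et3N opens the oxirane by E1cB elimination to (4R)-4-ethynyl-4-hydroxy-3,5,5-trimethylcyclohex-2-en-1-one F3, in which the C6–O bond is kept. TESOTf and 2,6-lutidine give its triethylsilyl ether F4, in which the bulky silyloxy group is pseudoaxial and the slim ethynyl group pseudoequatorial. Nucleophilic epoxidation (t-BuOOH, benzyltrimethylammonium hydroxide) should then attack C5 anti to the silyloxy group and give the 4,5-epoxy ketone F5. SmI2 in THF–MeOH cleaves the C4–O bond to give the β-hydroxy ketone F6. Hydroxy-directed Evans–Saksena reduction (Me4NBH(OAc)3, MeCN–AcOH) delivers hydride from the face of 5-OH and gives the 3,5-anti-diol F7. HF·pyridine then returns to the route at 8.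

Step 5. Facial selectivity could be poor, because the axial methyl group at C1 crowds the face to which the C3 hydroxy group directs the oxidant. The fallback uses reagent control and sets out from 4. Palladium-catalysed methoxycarbonylation (Pd(OAc)2, PPh3, CO, MeOH, Et3N, DMF) gives methyl (4S)-4-benzoyloxy-2,6,6-trimethylcyclohex-1-ene-1-carboxylate F8. Excess i-Bu2AlH reduces both esters to (1S)-4-(hydroxymethyl)-3,5,5-trimethylcyclohex-3-en-1-ol F9. Sharpless asymmetric epoxidation (Ti(OiPr)4, D-(−)-diethyl tartrate, t-BuOOH, 4 Å molecular sieves, CH2Cl2, −20 °C) delivers oxygen to the face of 3-OH and gives the epoxy diol F10. TEMPO with PhI(OAc)2 oxidises the primary alcohol to the epoxy aldehyde F11. Ohira–Bestmann homologation (dimethyl (1-diazo-2-oxopropyl)phosphonate, K2CO3, MeOH) then returns to the route at 7.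

Further compounds
F1 | step 15 | (E)-2,3-dibromoacrylic acid | OC(=O)/C(Br)=C\Br
F2 | step 15 | (Z)-3-bromo-5-[(E)-4-(tert-butyldimethylsilyloxy)-2-methylbut-2-enylidene]furan-2(5H)-one | CC(C)(C)[Si](C)(C)OC/C=C(C)/C=C1C=C(Br)C(=O)O/1
F3 | step 6 | (4R)-4-ethynyl-4-hydroxy-3,5,5-trimethylcyclohex-2-en-1-one | CC1=CC(=O)CC(C)(C)[C@@]1(O)C#C
F4 | step 6 | triethylsilyl ether of F3 | CC1=CC(=O)CC(C)(C)[C@@]1(O[Si](CC)(CC)CC)C#C
F5 | step 6 | 4,5-epoxy ketone with the oxirane trans to the 6-silyloxy group | C#C[C@]1(O[Si](CC)(CC)CC)C(C)(C)CC(=O)[C@@H]2O[C@]12C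
F6 | step 6 | 5-hydroxy-6-triethylsilyloxy 3-ketone | C#C[C@]1(O[Si](CC)(CC)CC)C(C)(C)CC(=O)C[C@]1(C)O
F7 | step 6 | 6-O-triethylsilyl ether of 8 | C#C[C@]1(O[Si](CC)(CC)CC)C(C)(C)C[C@@H](O)C[C@]1(C)O
F8 | step 5 | methyl (4S)-4-benzoyloxy-2,6,6-trimethylcyclohex-1-ene-1-carboxylate | CC1=C(C(=O)OC)C(C)(C)C[C@@H](OC(=O)c2ccccc2)C1
F9 | step 5 | (1S)-4-(hydroxymethyl)-3,5,5-trimethylcyclohex-3-en-1-ol | CC1=C(CO)C(C)(C)C[C@@H](O)C1
F10 | step 5 | epoxy diol with the oxirane cis to 3-OH | OC[C@]12C(C)(C)C[C@@H](O)C[C@@]1(C)O2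
F11 | step 5 | epoxy aldehyde with the oxirane cis to 3-OH | O=C[C@]12C(C)(C)C[C@@H](O)C[C@@]1(C)O2
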